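**Assumptions**
- The target has no stereocentres and no E/Z-capable alkene, so it is achiral and the "single enantiomer" requirement is moot.
- 3,6-Dimethoxybenzene-1,2-diol (4) is taken as a catalogue compound; I could not confirm this. If it is not stocked, it takes two steps from 2,5-dimethoxyphenol (MgCl2/Et3N/(CH2O)n ortho-formylation, then Dakin oxidation).

**Retrosynthetic overview**
1. No rings are formed; both benzene rings are purchased. The last step is removal of two MOM groups from ring A.
2. The C5' prenyl group comes from a para-Claisen rearrangement of the C2' O-prenyl ether. Both ortho positions are blocked, so the prenyl lands para to the phenol that is freed.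
3. The diaryl ether C–O bond comes from Pd-catalysed coupling of a ring-A aryl triflate with a ring-B phenol.
4. Ring A triflate: methyl 2,4,6-trihydroxybenzoate, bis-MOM protection, then triflation of the remaining H-bonded OH.
5. Ring B phenol: mono-O-prenylation of the symmetric 3,6-dimethoxycatechol, so there is no regiochemical question.

**Route**

Step 1
Reactants: 1, methyl 2,4,6-trihydroxybenzoate
Product: 2, methyl 2-hydroxy-4,6-bis(methoxymethoxy)benzoate
Conditions: MOMCl (2.2 equiv), i-Pr2NEt (2.5 equiv), CH2Cl2, 0 °C to rt
Reagents that add atoms: chloromethyl methyl ether (MOMCl), COCCl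
Why: O-alkylation (MOM protection) takes the 4-OH and one of the two equivalent ortho-OH groups; the last OH is hydrogen-bonded to the ester carbonyl and is left free.

Step 2
Reactants: 2, methyl 2-hydroxy-4,6-bis(methoxymethoxy)benzoate
Product: 3, methyl 2,4-bis(methoxymethoxy)-6-[(trifluoromethanesulfonyl)oxy]benzoate
Conditions: Tf2O (1.2 equiv), pyridine, CH2Cl2, 0 °C
Reagents that add atoms: triflic anhydride, O=S(=O)(OS(=O)(=O)C(F)(F)F)C(F)(F)F
Why: O-triflation of the only free phenol gives an aryl electrophile activated by the ortho ester; MOM ethers survive the buffered, cold conditions.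

Step 3
Reactants: 4, 3,6-dimethoxybenzene-1,2-diol (1.5 equiv); 5, prenyl bromide (1-bromo-3-methylbut-2-ene, 1.0 equiv)
Product: 6, 3,6-dimethoxy-2-[(3-methylbut-2-en-1-yl)oxy]phenol
Conditions: K2CO3 (1.0 equiv), degassed acetone, N2, rt to 40 °C; chromatograph, recover excess 4
Reagents that add atoms: prenyl bromide (5), CC(C)=CCBr
Why: Williamson mono-etherification of a symmetric catechol gives one mono-ether; excess diol suppresses the bis-ether, so the yield is statistical but the regiochemistry is unambiguous.

Step 4
Reactants: 3, the aryl triflate; 6, 3,6-dimethoxy-2-(prenyloxy)phenol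
Product: 7, methyl 2-{3,6-dimethoxy-2-[(3-methylbut-2-en-1-yl)oxy]phenoxy}-4,6-bis(methoxymethoxy)benzoate
Conditions: Pd(OAc)2 (5 mol %), tBuXPhos (10 mol %), K3PO4 (2 equiv), toluene, 100 °C, Ar
Reagents that add atoms: none (all product atoms come from 3 and 6)
Why: Buchwald–Hartwig-type Pd-catalysed C–O coupling; the ortho-ester makes the Ar–Pd electron-poor, favouring oxidative addition and C–O reductive elimination, and weak base in toluene limits triflate S–O cleavage.

Step 5
Reactants: 7, the O-prenyl diaryl ether
Product: 8, methyl 2-[2-hydroxy-3,6-dimethoxy-5-(3-methylbut-2-en-1-yl)phenoxy]-4,6-bis(methoxymethoxy)benzoate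
Conditions: PhNEt2, 190 °C, sealed tube, Ar, 2–4 h
Reagents that add atoms: none
Why: para-Claisen rearrangement (Claisen then Cope [3,3] shifts): both ortho positions of the prenyl ether carry OAr or OMe, so the prenyl relays to C5' (para), with double allyl inversion giving the linear prenyl and the free C2' phenol; no stereocentre is created.

Step 6
Reactants: 8, the bis-MOM ether
Product: 9, methyl 2,4-dihydroxy-6-[2-hydroxy-3,6-dimethoxy-5-(3-methylbut-2-en-1-yl)phenoxy]benzoate
Conditions: 3 M aq HCl/MeOH (1:5), 45 °C
Reagents that add atoms: none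
Why: Acid-catalysed acetal cleavage removes both MOM groups; MeOH keeps the ester as the methyl ester, and the prenyl group has no ortho free OH (neighbours are H and OMe), so chroman formation is not possible.

**Compound list**
1 | methyl 2,4,6-trihydroxybenzoate | COC(=O)c1c(O)cc(O)cc1O | starting material
2 | methyl 2-hydroxy-4,6-bis(methoxymethoxy)benzoate | COC(=O)c1c(O)cc(OCOC)cc1OCOC | intermediate
3 | methyl 2,4-bis(methoxymethoxy)-6-[(trifluoromethanesulfonyl)oxy]benzoate | COC(=O)c1c(OCOC)cc(OCOC)cc1OS(=O)(=O)C(F)(F)F | intermediate
4 | 3,6-dimethoxybenzene-1,2-diol | COc1ccc(OC)c(O)c1O | starting material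
5 | prenyl bromide (1-bromo-3-methylbut-2-ene) | CC(C)=CCBr | starting material
6 | 3,6-dimethoxy-2-[(3-methylbut-2-en-1-yl)oxy]phenol | COc1ccc(OC)c(OCC=C(C)C)c1O | intermediate
7 | methyl 2-{3,6-dimethoxy-2-[(3-methylbut-2-en-1-yl)oxy]phenoxy}-4,6-bis(methoxymethoxy)benzoate | COC(=O)c1c(OCOC)cc(OCOC)cc1Oc1c(OCC=C(C)C)c(OC)ccc1OC | intermediate
8 | methyl 2-[2-hydroxy-3,6-dimethoxy-5-(3-methylbut-2-en-1-yl)phenoxy]-4,6-bis(methoxymethoxy)benzoate | COC(=O)c1c(OCOC)cc(OCOC)cc1Oc1c(O)c(OC)cc(CC=C(C)C)c1OC | intermediate
9 | methyl 2,4-dihydroxy-6-[2-hydroxy-3,6-dimethoxy-5-(3-methylbut-2-en-1-yl)phenoxy]benzoate | COC(=O)c1c(O)cc(O)cc1Oc1c(O)c(OC)cc(CC=C(C)C)c1OC | target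

**Totals**
Total steps: 6 (convergent). Longest linear sequence: 5 (steps 1, 2, 4, 5, 6).

**Three steps most likely to fail**
1. Step 4 (Pd C–O coupling). The phenol is 2,6-dialkoxy-substituted and hindered, the triflate can lose its triflyl group to phenoxide, and Pd(0) may ionise the aryl prenyl ether. Fallback: switch to a copper Ullmann coupling of 6 with methyl 2-bromo-4,6-bis(methoxymethoxy)benzoate (CuI/picolinic acid/K3PO4, DMSO, 90 °C). The bromide is made from commercial 2-bromo-4,6-dimethoxybenzaldehyde by BBr3 demethylation, MOM protection, Pinnick oxidation and methylation. Cu(I) does not open allyl ethers and the ortho-ester accelerates the coupling.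
2. Step 5 (para-Claisen). Thermal loss of the prenyl group or lactonisation of the new phenol onto the ester could compete. Fallback: install the prenyl by cross-coupling instead. Couple 3 with a mono-TBS ether of 4, desilylate, brominate para to the free phenol (NBS, low temperature), then Pd-catalysed prenylation (Stille with tributyl(prenyl)stannane or Suzuki with prenyl-Bpin).
3. Step 6 (acidic MOM removal next to a prenyl group). HCl or MeOH could add across the trisubstituted alkene. Fallback: use an acid-free endgame by building ring A from 5,7-dihydroxy-2,2-dimethyl-4H-1,3-benzodioxin-4-one (7-OTBS, 5-OTf). After coupling and Claisen, NaOMe/MeOH opens the dioxinone directly to the methyl ester and 2-OH and removes the aryl silyl ether.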